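**Route overview**

- Cuts: C3–C4 of the pyranone (ring C) first, then the O1–C2 ether bond, then the O7–prenyl ether bond. Rings A and B are bought intact.
- Enabling feature: C4 (ketone) and C3 (enol C–OH) of ring C are neighbours, both at the carbonyl oxidation level, and are already linked the other way round through C2–O1–C8a–C4a. C4 can therefore come from an aryl aldehyde used with reversed polarity and C3 from an ester.
- Forward: O7-prenylation of 2,4-dihydroxybenzaldehyde; esterification and benzylic bromination of homoveratric acid; union of the halves by phenol O-alkylation (O1–C2); ring C, the only ring made, closed last at C3–C4.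
- Stereochemistry: the target has no stereocentre. The single sp3 centre on the way (future C2) is carried as a racemate and becomes sp2 in the last step.

Key step: step 5

Step 1
Reactants: 1 2,4-dihydroxybenzaldehyde; 2 prenyl bromide (1-bromo-3-methylbut-2-ene)
Product: 3 2-hydroxy-4-[(3-methylbut-2-en-1-yl)oxy]benzaldehyde
Conditions: K2CO3 (1.0 equiv), 2 (1.05 equiv), acetone, 40 °C
Reagents that add atoms: none
Why: Williamson etherification should occur at the 4-hydroxyl, which is para to the formyl group, more acidic and not tied up in the hydrogen bond that deactivates the 2-hydroxyl, so one equivalent of carbonate and the SN2-reactive allylic bromide should give the mono-ether.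

Step 2
Reactants: 4 (3,4-dimethoxyphenyl)acetic acid (homoveratric acid)
Product: 5 methyl 2-(3,4-dimethoxyphenyl)acetate
Conditions: MeOH, H2SO4 (cat.), reflux
Reagents that add atoms: methanol (CO)
Why: Fischer esterification, driven to completion by methanol as solvent, with no acid-sensitive group in the substrate.

Step 3
Reactants: 5 methyl 2-(3,4-dimethoxyphenyl)acetate
Product: 7 methyl 2-bromo-2-(3,4-dimethoxyphenyl)acetate (racemic), via trimethylsilyl ketene acetal 6 (not isolated)
Conditions: LiN(SiMe3)2 (1.1 equiv), THF, −78 °C; Me3SiCl (1.2 equiv), −78 °C; then NBS (1.05 equiv), −78 → 0 °C; 7 is used promptly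
Reagents that add atoms: N-bromosuccinimide (O=C1CCC(=O)N1Br); chlorotrimethylsilane (C[Si](C)(C)Cl)
Why: Electrophilic alpha-bromination of a silyl ketene acetal: the benzylic ester enolate is O-silylated by Me3SiCl to give 6, the only compound that carries the silyl group, and this ketene acetal, far more nucleophilic than the dimethoxyarene ring, should take up one bromine at carbon only with loss of the silyl group, while silyl trapping prevents enolate coupling with the bromo ester; the new stereocentre is formed as a racemate.

Step 4
Reactants: 3 2-hydroxy-4-[(3-methylbut-2-en-1-yl)oxy]benzaldehyde; 7 methyl 2-bromo-2-(3,4-dimethoxyphenyl)acetate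
Product: 8 methyl 2-(3,4-dimethoxyphenyl)-2-{2-formyl-5-[(3-methylbut-2-en-1-yl)oxy]phenoxy}acetate (racemic)
Conditions: K2CO3 (1.5 equiv), 7 (1.1 equiv), MeCN, 0 °C → rt
Reagents that add atoms: none
Why: Williamson O-alkylation in which the phenoxide of 3 displaces a secondary bromide doubly activated by the aryl ring and the ester, which should proceed at room temperature and so limit base-induced enolisation of the product; the centre stays racemic.

Step 5
Reactants: 8 methyl 2-(3,4-dimethoxyphenyl)-2-{2-formyl-5-[(3-methylbut-2-en-1-yl)oxy]phenoxy}acetate
Product: 10 the flavonol 2-(3,4-dimethoxyphenyl)-3-hydroxy-7-[(3-methylbut-2-en-1-yl)oxy]-4H-chromen-4-one, via chromane-3,4-dione 9 (not isolated)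
Conditions: 3-benzyl-5-(2-hydroxyethyl)-4-methylthiazolium chloride (20 mol %), Et3N (2.0 equiv), degassed 1,4-dioxane, 70 °C, argon; aq. NH4Cl work-up
Reagents that add atoms: none
Why: Proposed new method: Et3N frees the thiazol-2-ylidene, which adds to the aldehyde of 8 and after proton transfer gives the nucleophilic enaminol (acyl anion equivalent) whose carbon, the future C4, attacks the tethered ester carbonyl, the future C3; the tetrahedral adduct expels methoxide, the carbene leaves from the C4 alkoxide to give dione 9, and 9 enolises through its doubly activated C2–H to the conjugated, hydrogen-bonded flavonol 10. The closest known reaction types are the carbene-catalysed intramolecular crossed benzoin of salicylaldehyde-derived keto ethers, which gives 3-hydroxychroman-4-ones, and the intramolecular aldehyde–nitrile coupling to 3-aminochromones; an ester acceptor has no such precedent. Ring C closes in a 6-exo-trig mode at C3–C4. No stereocentre is formed and the racemic C2 of 8 ends up sp2, so nothing needs to be controlled there. The step needs acylation at the ester to win over homo-benzoin coupling of the aldehyde and over 5-exo aldol addition of the C2 ester enolate to the aldehyde; the short ether tether, the inductive activation of the ester by the alpha-aryloxy group, the weak amine base and the reversibility of both side reactions against the irreversible enolisation to 10 should secure this. An excess of amine is kept because the acidic 3-hydroxyl of 10 would otherwise protonate the free carbene and stop turnover, and the amine is not consumed in the net reaction.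

**Compound list**

1 | 2,4-dihydroxybenzaldehyde | O=Cc1ccc(O)cc1O | starting material
2 | prenyl bromide (1-bromo-3-methylbut-2-ene) | CC(C)=CCBr | starting material
3 | 2-hydroxy-4-[(3-methylbut-2-en-1-yl)oxy]benzaldehyde | O=Cc1ccc(OCC=C(C)C)cc1O | intermediate
4 | (3,4-dimethoxyphenyl)acetic acid | OC(=O)Cc1ccc(OC)c(OC)c1 | starting material
5 | methyl 2-(3,4-dimethoxyphenyl)acetate | COC(=O)Cc1ccc(OC)c(OC)c1 | intermediate
6 | {[2-(3,4-dimethoxyphenyl)-1-methoxyethenyl]oxy}trimethylsilane (mixture of double-bond isomers, not isolated) | COC(=Cc1ccc(OC)c(OC)c1)O[Si](C)(C)C | intermediate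
7 | methyl 2-bromo-2-(3,4-dimethoxyphenyl)acetate (racemic) | COC(=O)C(Br)c1ccc(OC)c(OC)c1 | intermediate
8 | methyl 2-(3,4-dimethoxyphenyl)-2-{2-formyl-5-[(3-methylbut-2-en-1-yl)oxy]phenoxy}acetate (racemic) | COC(=O)C(Oc1cc(OCC=C(C)C)ccc1C=O)c1ccc(OC)c(OC)c1 | intermediate
9 | 2-(3,4-dimethoxyphenyl)-7-[(3-methylbut-2-en-1-yl)oxy]chromane-3,4-dione (racemic, not isolated) | O=C1C(=O)c2ccc(OCC=C(C)C)cc2OC1c1ccc(OC)c(OC)c1 | intermediate
10 | 2-(3,4-dimethoxyphenyl)-3-hydroxy-7-[(3-methylbut-2-en-1-yl)oxy]-4H-chromen-4-one | COc1ccc(-c2oc3cc(OCC=C(C)C)ccc3c(=O)c2O)cc1OC | target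

**Count**

Total step count: 5.
Longest linear sequence: 4 steps (4 → 5 → 7 → 8 → 10; steps 2, 3, 4 and 5).

**Steps most likely to fail**

Step 5 (new method). The carbene–aldehyde adduct may fail to acylate the unreactive methyl ester. Material would then cycle through reversible homo-benzoin and aldol equilibria, or be lost slowly by adventitious oxidation of the aldehyde. The fallback builds ring C by the Algar–Flynn–Oyamada sequence and sets out from prenyl bromide 2. Commercial 2,4-dihydroxyacetophenone (CC(=O)c1ccc(O)cc1O) is alkylated at its 4-hydroxyl with 2 (K2CO3, acetone) to give 1-{2-hydroxy-4-[(3-methylbut-2-en-1-yl)oxy]phenyl}ethanone F1. Claisen–Schmidt condensation of this ketone with 3,4-dimethoxybenzaldehyde (KOH, EtOH, rt) should give (E)-3-(3,4-dimethoxyphenyl)-1-{2-hydroxy-4-[(3-methylbut-2-en-1-yl)oxy]phenyl}prop-2-en-1-one F2. Oxidative cyclisation with alkaline hydrogen peroxide (NaOH, 30% H2O2, MeOH, 0 °C → rt) closes the pyranone and installs the 3-hydroxyl, coming back to the route at target 10. The chalcone has no 6'-substituent, which favours the flavonol over the aurone, and the electron-rich prenyl alkene should not react with the nucleophilic peroxide.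

Step 4. Under the basic alkylation conditions the new ether may enolise at its benzylic alpha-carbon and add to the neighbouring aldehyde in a 5-exo aldol closure. The labile benzylic bromide may also be lost by solvolysis before it is alkylated. The fallback forms the same O1–C2 bond without base and sets out from ester 5. Hydroxylation of the enolate (LiN(SiMe3)2, THF, −78 °C; then 2-(phenylsulfonyl)-3-phenyloxaziridine) should give methyl 2-(3,4-dimethoxyphenyl)-2-hydroxyacetate F3 as the racemate. Mitsunobu etherification of this alcohol with phenol 3 (PPh3, diisopropyl azodicarboxylate, THF, 0 °C → rt) comes back to the route at 8. The acidic salicylaldehyde phenol and an alpha-hydroxy ester are both standard partners for this reaction.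

Step 3. Bromination may go on to the dibromo ester or attack the electron-rich ring B. The electron-rich benzylic bromide may also ionise and hydrolyse during work-up. The fallback puts the bromine in through a diazo ester and sets out from ester 5. Regitz diazo transfer (4-acetamidobenzenesulfonyl azide, DBU, MeCN, rt) should give methyl 2-diazo-2-(3,4-dimethoxyphenyl)acetate F4. Treatment with HBr (48% aq., CH2Cl2, 0 °C) protonates the diazo carbon, nitrogen leaves and bromide is captured, coming back to the route at 7. Exactly one bromine is delivered at the benzylic carbon and no electrophilic bromine source touches the ring.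

**Further compounds**

F1 | step 5 | 1-{2-hydroxy-4-[(3-methylbut-2-en-1-yl)oxy]phenyl}ethanone | CC(=O)c1ccc(OCC=C(C)C)cc1O
F2 | step 5 | (E)-3-(3,4-dimethoxyphenyl)-1-{2-hydroxy-4-[(3-methylbut-2-en-1-yl)oxy]phenyl}prop-2-en-1-one | O=C(/C=C/c1ccc(OC)c(OC)c1)c1ccc(OCC=C(C)C)cc1O
F3 | step 4 | methyl 2-(3,4-dimethoxyphenyl)-2-hydroxyacetate (racemic) | COC(=O)C(O)c1ccc(OC)c(OC)c1
F4 | step 3 | methyl 2-diazo-2-(3,4-dimethoxyphenyl)acetate | COC(=O)C(=[N+]=[N-])c1ccc(OC)c(OC)c1
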